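# Proposed total synthesis of CNP0231903.1 from (R)-carvone by allylsilane–aldehyde closure of ring A

## Analysis of the target

The target is a labdane-type diterpenoid: a trans-fused decalin (rings A and B) with a tetrasubstituted C8=C9 alkene. C8 carries a methyl group, and C9 carries a two-carbon chain (C11–C12) that ends at the β-carbon (C13) of a butenolide. There are five stereocentres. C2 bears an α (equatorial) hydroxyl. C4 is quaternary, with an α-methyl and a β (axial) hydroxymethyl group, C19. C5 has an α-hydrogen, C6 an α (equatorial) acetoxy group, and C10 is quaternary with a β-methyl. C4, C5, C6 and C10 are contiguous, and C2 stands 1,3 to both quaternary carbons, so all five centres can be related through one chair of ring A and its fusion to ring B.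

The sensitive groups are:
- the butenolide, which does not tolerate strong base, hydride or organometallic nucleophiles;
- the secondary acetate, which can migrate to the C19 hydroxyl through a six-membered transition state;
- the tetrasubstituted alkene, which can isomerise under acid.

The synthesis is hard because two quaternary carbons flank C5, three oxygen functions must be introduced with only one of them acylated, and the hindered alkene must be placed unambiguously.

The strategy rests on ring B. C5 with its C4 branch, C6, C7, C8 with its methyl group, a C9 oxygen handle and C10 are the carbon framework of (R)-carvone. Its isopropenyl group supplies C3, C4 and C19, so ring A can be closed onto this terpene by one C2–C3 bond.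

## Retrosynthetic reasoning

**Silyl ethers last.** Target 31 is traced back to the bis-silyl ether 30. The acetate has to be placed on C6 while the C2 and C19 oxygens are blocked. The final deprotection must be non-basic so that the acetate does not migrate to C19 and the butenolide is not opened.

**C12–C13.** The butenolide is attached intact and late. Cutting C12–C13 gives the alkylborane 29 and 4-bromofuran-2(5H)-one 28. Borane 29 comes from hydroboration of the terminal vinyl group of diene 27. The lactone therefore never meets the hydride, base and enolate chemistry used earlier, and the forward reaction is an sp3–sp2 Suzuki–Miyaura coupling on a vinylogous acyl bromide.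

**C9–C11 and the C8=C9 alkene.** Diene 27 is cut at C9–C11 into the enol triflate 25 and tributyl(vinyl)stannane 26. Triflate 25 is the O-sulfonylated form of enolate 24, which arises by conjugate hydride addition to enone 23. Because C10 is quaternary, this enolate can only be the C8–C9 enolate, so the tetrasubstituted alkene is placed without isomer problems. Adding a carbon nucleophile to the C9 ketone and then removing the tertiary allylic oxygen with transposition would pass through an allyl cation next to the C6 ester, so that path is not used.

**C6–O.** Acetate 23 comes from alcohol 21 and acetic anhydride 22. The C6–O bond of 21 is cut back to the silyl dienol ether 20, in which C6 is the nucleophilic γ-terminus of the enone system inherited from 1. The forward oxidation must come from the α face. At that stage the β face is covered by the axial C10 methyl and the axial C19 substituent, which is why C4 is completed before C6 is oxidised.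

**C4 quaternary centre.** Dienol ether 20 comes from alcohol 19, the reduction product of aldehyde 18. In 18 the C4–CH3 bond is cut, giving the enolate 17 of aldehyde 16 and iodomethane 2. Methylation from the equatorial α face leaves the one-carbon oxygenated group axial, as the target requires. Aldehyde 16 is the 1,2-hydride-shift isomer of epoxide 15, made from the exocyclic alkene of 14, the silyl ether of 13.

**C2–C3 (key disconnection).** The methylidene alcohol 13 is opened between C2 and C3 to the allylsilane aldehyde 12. This cut is chosen because it creates the C2 oxygen in the ring-forming step, leaves an exocyclic alkene as the handle for the C4 quaternary centre, and needs only a trans relationship of two arms on ring B, which carvone alkylation provides.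

**Functional group adjustment to 12.** Aldehyde 12 comes from diol 11 by double oxidation, and 11 from ester 10 by reduction. The allylsilane of 10 comes from the allylic chloride 8 and hexamethyldisilane 9, and 8 from the isopropenyl compound 7 by ene-type chlorination.

**C10 quaternary centre.** Ester 7 is cut at C10–C1 into the enolate 6 of methylcarvone 4 and tert-butyl bromoacetate 5. Compound 4 is cut at C10–CH3 into (R)-carvone 1, through its dienolate 3, and iodomethane 2. The order, methyl first and acetate arm second, is dictated by the second alkylation occurring anti to the isopropenyl group, which puts the arm trans and the methyl cis to the future C5–C4 bond.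

## Alternatives that were turned down

**Alternative 1: oxidative radical bicyclisation of an acyclic keto ester.**
- Disconnection: C4–C5 and C9–C10 are cut, opening both rings to the acyclic β-keto ester A1, which already carries the C6 acetate.
- Forward key step: a trivalent manganese carboxylate with a divalent copper co-oxidant generates the C4 radical. This adds to C5, the resulting C10 radical adds to C9, and oxidation of the C8 radical ends the cascade as the exocyclic alkene of A2.
- For: this is the most economical construction of the skeleton. Two rings, two C–C bonds and the C4, C5, C9 and C10 centres are formed in one step, and the C19 ester arrives axial.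
- Against: the ring A oxygen of A2 sits on C3, so a 1,2-carbonyl transposition with control of an equatorial C2 alcohol is needed. The alkene is exocyclic and must be moved into the tetrasubstituted position without stopping at C7=C8, where the C6 acetate would become allylic. Facial control of the whole cascade rests on the single acetoxy stereocentre of A1, which itself needs an enantioselective synthesis.
- Comparison: on bonds formed per step this alternative is stronger than the chosen route. The chosen route places oxygen on C2 in the ring closure itself and takes C5 and C10 from a cheap terpene, so it avoids the corrective steps that would follow A2.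

**Alternative 2: ring B by intramolecular ketone alkenylation.**
- Disconnection: C7–C8 is cut, leaving the fully substituted ring A ketone A3 with an acetyl group on C5 and an enol triflate arm on C10.
- Forward key step: the methyl ketone enolate of A3 couples with the enol triflate under a zerovalent palladium phosphine catalyst and base, closing ring B to the keto ester A4.
- For: the tetrasubstituted C8=C9 alkene is formed directly and in the right place, with the C6 carbonyl and a C9 carbon handle present. On this point it is stronger than the chosen route, which needs a reductive triflation and two couplings.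
- Against: the difficulty is moved into A3, a cyclohexane with four stereocentres, two of them quaternary and flanking C5, and a tetrasubstituted (E)-enol triflate on a neopentyl carbon. Hydride reduction of the C6 ketone of A4 would come from the open α face and give the axial 6β alcohol, the wrong epimer. The C7 methylene of A4 is activated by both the ketone and the unsaturated ester, so alkene migration is a risk under basic conditions. The C9 ester must be homologated before the butenolide can be built.
- Comparison: the chosen route reaches its cyclisation substrate in six steps and introduces the C6 oxygen directly in the α configuration.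

**Alternative 3: asymmetric quinone Diels–Alder for ring A.**
- Disconnection: C1–C10 and C4–C5 are cut, giving the quinone A5 and the silyloxy dienoate A6.
- Forward key step: a cationic chiral oxazaborolidine Lewis acid derived from a prolinol promotes the cycloaddition to the cis-fused enedione A7.
- For: this is the most convergent plan. Two achiral building blocks give all ring carbons, oxygen at C2, C6 and C9 and the C19 carbon in one catalytic enantioselective step. On convergence and on the number of steps to an oxygenated decalin it is stronger than the chosen route.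
- Against: A7 is cis-fused and must be epimerised at C5. It holds a masked ketone and two ring ketones of similar reactivity that must be told apart. The C4 quaternary centre still has to be made by enolate methylation in the presence of two enolisable ketones. The C6 ketone again reduces to the wrong, axial alcohol with simple hydrides.
- Comparison: the chosen route carries a single ketone through the sequence, introduces each oxygen in its final configuration (C2 in the ring closure, C6 by a face-selective oxidation), and needs no specialised catalyst for absolute configuration.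

Key step: step 7

Remark on the chemistry: the bicyclic intermediates are described with labdane ring numbering (C1–C10; C17 is the methyl on C8, C19 the β carbon on C4, C20 the methyl on C10), and β is the face of the C10 methyl. Compound 4 is carried forward as the mixture of C6 epimers, because that centre becomes trigonal again in step 2.

## Route

Step 1
Reactants: 1 (R)-carvone; 2 iodomethane
Product: 4 (5R)-2,6-dimethyl-5-(prop-1-en-2-yl)cyclohex-2-en-1-one (6-methylcarvone; both C6 epimers), via lithium dienolate of carvone 3 (not isolated)
Conditions: LiN(i-Pr)2, THF, −78 °C; MeI, −78 → 0 °C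
Reagents that add atoms: iodomethane (2), CI
Why: Kinetic deprotonation of carvone occurs at the α′-methylene to give the cross-conjugated dienolate, and C-methylation there is a standard enolate alkylation; the new centre need not be controlled because it is flattened again in step 2.

Step 2
Reactants: 4 6-methylcarvone; 5 tert-butyl bromoacetate
Product: 7 tert-butyl 2-[(1S,6S)-1,3-dimethyl-2-oxo-6-(prop-1-en-2-yl)cyclohex-3-en-1-yl]acetate (acetate arm trans to isopropenyl), via lithium enolate of methylcarvone 6 (not isolated)
Conditions: LiN(i-Pr)2, THF, −78 °C; BrCH2CO2t-Bu, DMPU, −78 → −20 °C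
Reagents that add atoms: tert-butyl bromoacetate (5), CC(C)(C)OC(=O)CBr
Why: The tetrasubstituted enolate is alkylated on the face opposite the neighbouring isopropenyl group (enolate alkylation under 1,2-induction), which puts the acetate arm trans and the methyl cis to isopropenyl and so sets the quaternary carbon that becomes C10; the bulky ester suppresses Claisen side reactions.

Step 3
Reactants: 7 isopropenyl keto ester
Product: 8 tert-butyl 2-[(1S,6R)-6-(3-chloroprop-1-en-2-yl)-1,3-dimethyl-2-oxocyclohex-3-en-1-yl]acetate
Conditions: Ca(OCl)2, CO2 (solid), CH2Cl2/H2O, 0 °C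
Reagents that add atoms: calcium hypochlorite, [Ca+2].[O-]Cl.[O-]Cl
Why: Hypochlorous acid formed in the flask chlorinates the electron-rich 1,1-disubstituted alkene in an ene-type allylic chlorination with double-bond shift, while the electron-poor enone alkene does not react.

Step 4
Reactants: 8 allylic chloride; 9 hexamethyldisilane
Product: 10 tert-butyl 2-[(1S,6R)-1,3-dimethyl-2-oxo-6-[3-(trimethylsilyl)prop-1-en-2-yl]cyclohex-3-en-1-yl]acetate
Conditions: Me3SiSiMe3, Pd(PPh3)4 (5 mol %), toluene, 100 °C, sealed tube
Reagents that add atoms: hexamethyldisilane (9), C[Si](C)(C)[Si](C)(C)C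
Why: Oxidative addition of zerovalent palladium to the allylic chloride gives a 2-substituted π-allyl complex with two equivalent CH2 termini, which is silylated by the disilane (palladium-catalysed allylic silylation); the conditions are neutral, so the ketone and the ester are spared, and the π-allyl has no hydrogen placed for diene formation.

Step 5
Reactants: 10 allylsilane keto ester
Product: 11 (5R,6S)-6-(2-hydroxyethyl)-2,6-dimethyl-5-[3-(trimethylsilyl)prop-1-en-2-yl]cyclohex-2-en-1-ol (both C1 epimers)
Conditions: i-Bu2AlH (excess), CH2Cl2, −78 °C → rt; aqueous tartrate work-up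
Reagents that add atoms: none
Why: Excess aluminium hydride reduces the ester to the primary alcohol and the enone carbonyl by 1,2-addition, the allylsilane being inert; the configuration of the new carbinol carbon is irrelevant because it is oxidised again in step 6.

Step 6
Reactants: 11 diol
Product: 12 2-[(1S,6R)-1,3-dimethyl-2-oxo-6-[3-(trimethylsilyl)prop-1-en-2-yl]cyclohex-3-en-1-yl]acetaldehyde
Conditions: (COCl)2, DMSO, CH2Cl2, −78 °C; Et3N, −78 → 0 °C
Reagents that add atoms: none
Why: In the Swern oxidation both hydroxyls are activated before base is added, so the keto aldehyde should form without passing through a lactol that would be oxidised to a lactone; the allylsilane tolerates the cold, briefly acidic medium.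

Step 7
Reactants: 12 allylsilane keto aldehyde
Product: 13 (4aS,7S,8aS)-7-hydroxy-2,8a-dimethyl-5-methylidene-4a,5,6,7,8,8a-hexahydronaphthalen-1(4H)-one (labdane numbering: 2α-hydroxy-4-methylidene-Δ7-9-one, 5α-H, 10β-methyl)
Conditions: BF3·OEt2 (1.1 equiv), CH2Cl2, −78 °C; aq. NaHCO3
Reagents that add atoms: none
Why: The boron Lewis acid binds the aldehyde oxygen, the alkene carbon γ to silicon adds to C2 to give a β-silyl cation stabilised by the C–Si bond, and loss of the silyl group leaves the exocyclic C4=C19 alkene. This is the intramolecular Hosomi–Sakurai reaction, whose closest precedent is the Lewis-acid cyclisation of allylsilane aldehydes of the same tether length to 3-methylidenecyclohexanols. Ring A closes as a six-membered carbocycle, 6-exo-trig with respect to the carbonyl group, with the allyl unit becoming part of the ring. The two reacting arms are trans and both equatorial on ring B, so a chair-like transition state leads directly to the trans-decalin. The only new stereocentre is C2: in the open, non-chelated chair the Lewis-acid-bound oxygen should take the equatorial position, anti to the reacting alkene, because the axial position would meet the axial C10 methyl in a 1,3-diaxial contact, and this gives the 2α alcohol. The step needs chemoselectivity for the aldehyde over the enone, which is secured by the much higher electrophilicity of the aldehyde and by the fact that conjugate attack at C7 would require an axial C5 arm and a bridged ring. Low temperature and one equivalent of Lewis acid keep protodesilylation in check, and C5 and C10 are not touched.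

Step 8
Reactants: 13 hydroxy enone
Product: 14 2α-(tert-butyldimethylsilyloxy)-4-methylidene-Δ7-9-one (silyl ether of 13)
Conditions: TBSCl, imidazole, DMF, rt
Reagents that add atoms: tert-butyldimethylsilyl chloride, CC(C)(C)[Si](C)(C)Cl
Why: Standard silylation of an unhindered equatorial secondary alcohol; the group has to last until the final step.

Step 9
Reactants: 14 silyl ether
Product: 15 spiro-epoxide of 14 at C4/C19 (either configuration at C4)
Conditions: mCPBA, NaHCO3, CH2Cl2, 0 °C
Reagents that add atoms: 3-chloroperbenzoic acid, OOC(=O)c1cccc(Cl)c1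
Why: Prilezhaev epoxidation is selective for the electron-rich exocyclic alkene over the conjugated C7=C8 bond; the epoxide configuration is irrelevant because C4 becomes trigonal again in step 11.

Step 10
Reactants: 15 epoxide
Product: 16 2α-(tert-butyldimethylsilyloxy)-8,10β-dimethyl-9-oxo-5αH-octal-7-ene-4-carbaldehyde (both C4 epimers)
Conditions: BF3·OEt2 (0.2 equiv), CH2Cl2, −78 °C
Reagents that add atoms: none
Why: Meinwald rearrangement: the Lewis acid opens the epoxide at the tertiary carbon C4 and a 1,2-hydride shift from C19 gives the aldehyde; C19 carries only hydrogen, so no carbon migration can compete.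

Step 11
Reactants: 16 aldehyde; 2 iodomethane
Product: 18 2α-(tert-butyldimethylsilyloxy)-4α,8,10β-trimethyl-9-oxo-5αH-octal-7-ene-4β-carbaldehyde, via potassium enolate of the aldehyde 17 (not isolated)
Conditions: KOt-Bu (1.05 equiv), MeI (excess), THF/t-BuOH, 0 °C
Reagents that add atoms: iodomethane (2), CI
Why: The α-branched aldehyde is several pK units more acidic than the C6 hydrogens of the enone, so one equivalent of base should give the exocyclic aldehyde enolate, which is C-methylated (aldehyde enolate alkylation) from the equatorial α face, away from the axial C10 methyl; this leaves the formyl group axial (β) and sets the C4 quaternary centre.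

Step 12
Reactants: 18 quaternary aldehyde
Product: 19 2α-(tert-butyldimethylsilyloxy)-19-hydroxy-4α,8,10β-trimethyl-5αH-octal-7-en-9-one
Conditions: NaBH4, EtOH/CH2Cl2, −40 °C
Reagents that add atoms: none
Why: Chemoselective borohydride reduction: at low temperature the aldehyde is reduced much faster than the hindered, conjugated C9 ketone, and no stereocentre is created.

Step 13
Reactants: 19 hydroxy enone
Product: 20 2α,19-bis(tert-butyldimethylsilyloxy)-9-(tert-butyldimethylsilyloxy)-4α,8,10β-trimethyl-5αH-octala-6,8-diene (silyl dienol ether)
Conditions: TBSOTf (3 equiv), Et3N, CH2Cl2, 0 °C → rt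
Reagents that add atoms: tert-butyldimethylsilyl trifluoromethanesulfonate, CC(C)(C)[Si](C)(C)OS(=O)(=O)C(F)(F)F
Why: The silyl triflate with amine base silylates the neopentyl alcohol and, by O-silylation of the enone and loss of a C6 proton, gives the extended silyl dienol ether; C10 is quaternary, so no cross-conjugated isomer can form.

Step 14
Reactants: 20 silyl dienol ether
Product: 21 2α,19-bis(tert-butyldimethylsilyloxy)-6α-hydroxy-4α,8,10β-trimethyl-5αH-octal-7-en-9-one
Conditions: mCPBA, NaHCO3, CH2Cl2, −20 °C; aqueous work-up
Reagents that add atoms: 3-chloroperbenzoic acid, OOC(=O)c1cccc(Cl)c1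
Why: Vinylogous Rubottom oxidation: the peracid attacks the terminal C6=C7 bond of the silyloxydiene and the epoxide opens with push from the enol ether, giving the γ-hydroxy enone after loss of silicon; attack should come from the α face because the β face of C6 is covered by the axial C10 methyl and the axial C19 silyloxymethyl group, which sets C6.

Step 15
Reactants: 21 γ-hydroxy enone; 22 acetic anhydride
Product: 23 6α-acetoxy-2α,19-bis(tert-butyldimethylsilyloxy)-4α,8,10β-trimethyl-5αH-octal-7-en-9-one
Conditions: Ac2O, DMAP, pyridine, CH2Cl2, rt
Reagents that add atoms: acetic anhydride (22), CC(=O)OC(C)=O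
Why: DMAP-catalysed acylation of the only free hydroxyl; the two other oxygens are silylated, which is what places the acetate on C6 alone.

Step 16
Reactants: 23 γ-acetoxy enone
Product: 25 6α-acetoxy-2α,19-bis(tert-butyldimethylsilyloxy)-4α,8,10β-trimethyl-5αH-octal-8-en-9-yl trifluoromethanesulfonate, via lithium C8–C9 enolate 24 (not isolated)
Conditions: LiBH(s-Bu)3 (1.1 equiv), THF, −78 °C; then PhNTf2, −78 → 0 °C
Reagents that add atoms: N-phenylbis(trifluoromethanesulfonimide), O=S(=O)(N(c1ccccc1)S(=O)(=O)C(F)(F)F)C(F)(F)F
Why: Conjugate hydride delivery to C7, the unsubstituted β-position of the enone, gives the tetrasubstituted enolate regiospecifically, and O-sulfonylation by the triflimide completes a reductive triflation; this fixes the C8=C9 bond and removes the C7=C8 bond without touching C6, and the equatorial acetate cannot reach the enolate carbon.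

Step 17
Reactants: 25 enol triflate; 26 tributyl(vinyl)stannane
Product: 27 6α-acetoxy-2α,19-bis(tert-butyldimethylsilyloxy)-9-ethenyl-4α,8,10β-trimethyl-5αH-octal-8-ene
Conditions: CH2=CHSnBu3, Pd(PPh3)4 (5 mol %), LiCl, THF, reflux
Reagents that add atoms: tributyl(vinyl)stannane (26), C=C[Sn](CCCC)(CCCC)CCCC
Why: Stille coupling of a hindered cyclohexenyl triflate with a vinylstannane in the presence of LiCl; the acetate is homoallylic, not allylic, so it cannot ionise, and the neutral medium leaves it intact.

Step 18
Reactants: 27 diene; 28 4-bromofuran-2(5H)-one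
Product: 30 6α-acetoxy-2α,19-bis(tert-butyldimethylsilyloxy)labda-8,13-dien-15,16-olide, via B-alkyl-9-borabicyclo[3.3.1]nonane 29 (not isolated)
Conditions: 9-BBN, THF, 0 °C → rt; then 28, Pd(dppf)Cl2 (5 mol %), AsPh3, K3PO4 (aq.), DMF, rt
Reagents that add atoms: 4-bromofuran-2(5H)-one (28), BrC1=CC(=O)OC1
Why: The bulky borane hydroborates only the monosubstituted vinyl group, with boron on C12, and the B-alkyl Suzuki–Miyaura coupling with the β-bromobutenolide, a vinylogous acyl bromide that undergoes fast oxidative addition, forms C12–C13 under a mild phosphate base.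

Step 19
Reactants: 30 bis-silyl ether
Product: 31 6α-acetoxy-2α,19-dihydroxylabda-8,13-dien-15,16-olide (CNP0231903.1)
Conditions: HF·pyridine, pyridine, THF, 0 °C → rt
Reagents that add atoms: none
Why: Fluoride-mediated cleavage of both silyl ethers in a buffered, weakly acidic medium that should neither hydrolyse the acetate nor let it migrate to the C19 hydroxyl, and that leaves the butenolide and the tetrasubstituted alkene intact.

## Compound list

1 | (R)-carvone, (5R)-2-methyl-5-(prop-1-en-2-yl)cyclohex-2-en-1-one | CC1=CC[C@H](CC1=O)C(C)=C | starting material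
2 | iodomethane | CI | starting material
3 | lithium (3R)-6-methyl-3-(prop-1-en-2-yl)cyclohexa-1,5-dien-1-olate (cross-conjugated dienolate of 1) | CC1=CC[C@H](C=C1O[Li])C(C)=C | intermediate
4 | (5R)-2,6-dimethyl-5-(prop-1-en-2-yl)cyclohex-2-en-1-one (6-methylcarvone, C6 epimers) | CC1=CC[C@H](C(C)C1=O)C(C)=C | intermediate
5 | tert-butyl bromoacetate | CC(C)(C)OC(=O)CBr | starting material
6 | lithium enolate of 4 (O–Li on C1, C1=C6) | CC1=CC[C@H](C(C)=C1O[Li])C(C)=C | intermediate
7 | tert-butyl 2-[(1S,6S)-1,3-dimethyl-2-oxo-6-(prop-1-en-2-yl)cyclohex-3-en-1-yl]acetate | C1C=C(C)C(=O)[C@@](C)(CC(=O)OC(C)(C)C)[C@@H]1C(=C)C | intermediate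
8 | tert-butyl 2-[(1S,6R)-6-(3-chloroprop-1-en-2-yl)-1,3-dimethyl-2-oxocyclohex-3-en-1-yl]acetate | C1C=C(C)C(=O)[C@@](C)(CC(=O)OC(C)(C)C)[C@@H]1C(=C)CCl | intermediate
9 | hexamethyldisilane | C[Si](C)(C)[Si](C)(C)C | starting material
10 | tert-butyl 2-[(1S,6R)-1,3-dimethyl-2-oxo-6-[3-(trimethylsilyl)prop-1-en-2-yl]cyclohex-3-en-1-yl]acetate | C1C=C(C)C(=O)[C@@](C)(CC(=O)OC(C)(C)C)[C@@H]1C(=C)C[Si](C)(C)C | intermediate
11 | (5R,6S)-6-(2-hydroxyethyl)-2,6-dimethyl-5-[3-(trimethylsilyl)prop-1-en-2-yl]cyclohex-2-en-1-ol (C1 epimers) | C1C=C(C)C(O)[C@@](C)(CCO)[C@@H]1C(=C)C[Si](C)(C)C | intermediate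
12 | 2-[(1S,6R)-1,3-dimethyl-2-oxo-6-[3-(trimethylsilyl)prop-1-en-2-yl]cyclohex-3-en-1-yl]acetaldehyde | C1C=C(C)C(=O)[C@@](C)(CC=O)[C@@H]1C(=C)C[Si](C)(C)C | intermediate
13 | (4aS,7S,8aS)-7-hydroxy-2,8a-dimethyl-5-methylidene-4a,5,6,7,8,8a-hexahydronaphthalen-1(4H)-one (2α-hydroxy-4-methylidene-Δ7-9-one) | C1C=C(C)C(=O)[C@@]2(C)C[C@@H](O)CC(=C)[C@H]12 | intermediate
14 | 2α-(tert-butyldimethylsilyloxy)-8,10β-dimethyl-4-methylidene-5αH-octal-7-en-9-one | C1C=C(C)C(=O)[C@@]2(C)C[C@@H](O[Si](C)(C)C(C)(C)C)CC(=C)[C@H]12 | intermediate
15 | 4,19-epoxide of 14 (spiro-oxirane at C4, either configuration) | C1C=C(C)C(=O)[C@@]2(C)C[C@@H](O[Si](C)(C)C(C)(C)C)CC3(CO3)[C@H]12 | intermediate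
16 | 2α-(tert-butyldimethylsilyloxy)-8,10β-dimethyl-9-oxo-5αH-octal-7-ene-4-carbaldehyde (C4 epimers) | C1C=C(C)C(=O)[C@@]2(C)C[C@@H](O[Si](C)(C)C(C)(C)C)CC(C=O)[C@H]12 | intermediate
17 | potassium enolate of 16 (exocyclic C4=C19–OK) | C1C=C(C)C(=O)[C@@]2(C)C[C@@H](O[Si](C)(C)C(C)(C)C)CC(=CO[K])[C@H]12 | intermediate
18 | 2α-(tert-butyldimethylsilyloxy)-4α,8,10β-trimethyl-9-oxo-5αH-octal-7-ene-4β-carbaldehyde | C1C=C(C)C(=O)[C@@]2(C)C[C@@H](O[Si](C)(C)C(C)(C)C)C[C@](C)(C=O)[C@H]12 | intermediate
19 | 2α-(tert-butyldimethylsilyloxy)-19-hydroxy-4α,8,10β-trimethyl-5αH-octal-7-en-9-one | C1C=C(C)C(=O)[C@@]2(C)C[C@@H](O[Si](C)(C)C(C)(C)C)C[C@](C)(CO)[C@H]12 | intermediate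
20 | 2α,9,19-tris(tert-butyldimethylsilyloxy)-4α,8,10β-trimethyl-5αH-octala-6,8-diene | C1=CC(C)=C(O[Si](C)(C)C(C)(C)C)[C@@]2(C)C[C@@H](O[Si](C)(C)C(C)(C)C)C[C@](C)(CO[Si](C)(C)C(C)(C)C)[C@H]12 | intermediate
21 | 2α,19-bis(tert-butyldimethylsilyloxy)-6α-hydroxy-4α,8,10β-trimethyl-5αH-octal-7-en-9-one | O[C@H]1C=C(C)C(=O)[C@@]2(C)C[C@@H](O[Si](C)(C)C(C)(C)C)C[C@](C)(CO[Si](C)(C)C(C)(C)C)[C@H]12 | intermediate
22 | acetic anhydride | CC(=O)OC(C)=O | starting material
23 | 6α-acetoxy-2α,19-bis(tert-butyldimethylsilyloxy)-4α,8,10β-trimethyl-5αH-octal-7-en-9-one | CC(=O)O[C@H]1C=C(C)C(=O)[C@@]2(C)C[C@@H](O[Si](C)(C)C(C)(C)C)C[C@](C)(CO[Si](C)(C)C(C)(C)C)[C@H]12 | intermediate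
24 | lithium enolate from 23 (O–Li on C9, C8=C9, C7 saturated) | CC(=O)O[C@H]1CC(C)=C(O[Li])[C@@]2(C)C[C@@H](O[Si](C)(C)C(C)(C)C)C[C@](C)(CO[Si](C)(C)C(C)(C)C)[C@H]12 | intermediate
25 | 6α-acetoxy-2α,19-bis(tert-butyldimethylsilyloxy)-4α,8,10β-trimethyl-5αH-octal-8-en-9-yl trifluoromethanesulfonate | CC(=O)O[C@H]1CC(C)=C(OS(=O)(=O)C(F)(F)F)[C@@]2(C)C[C@@H](O[Si](C)(C)C(C)(C)C)C[C@](C)(CO[Si](C)(C)C(C)(C)C)[C@H]12 | intermediate
26 | tributyl(vinyl)stannane | C=C[Sn](CCCC)(CCCC)CCCC | starting material
27 | 6α-acetoxy-2α,19-bis(tert-butyldimethylsilyloxy)-9-ethenyl-4α,8,10β-trimethyl-5αH-octal-8-ene | CC(=O)O[C@H]1CC(C)=C(C=C)[C@@]2(C)C[C@@H](O[Si](C)(C)C(C)(C)C)C[C@](C)(CO[Si](C)(C)C(C)(C)C)[C@H]12 | intermediate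
28 | 4-bromofuran-2(5H)-one | BrC1=CC(=O)OC1 | starting material
29 | B-alkyl-9-borabicyclo[3.3.1]nonane from 27 (boron on C12) | CC(=O)O[C@H]1CC(C)=C(CCB3C4CCCC3CCC4)[C@@]2(C)C[C@@H](O[Si](C)(C)C(C)(C)C)C[C@](C)(CO[Si](C)(C)C(C)(C)C)[C@H]12 | intermediate
30 | 6α-acetoxy-2α,19-bis(tert-butyldimethylsilyloxy)labda-8,13-dien-15,16-olide | CC(=O)O[C@H]1CC(C)=C(CCC3=CC(=O)OC3)[C@@]2(C)C[C@@H](O[Si](C)(C)C(C)(C)C)C[C@](C)(CO[Si](C)(C)C(C)(C)C)[C@H]12 | intermediate
31 | 6α-acetoxy-2α,19-dihydroxylabda-8,13-dien-15,16-olide (CNP0231903.1) | CC(=O)O[C@H]1CC(C)=C(CCC2=CC(=O)OC2)[C@@]2(C)C[C@@H](O)C[C@](C)(CO)[C@H]12 | target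

## Step count and least certain steps

Total step count: 19. Longest linear sequence: 19 steps from (R)-carvone 1.

**Step 7 (key step).** The most likely failure is poor facial selectivity at the aldehyde carbon. A gauche arrangement of carbonyl and alkene can compete in intramolecular allylsilane additions, and it would give the axial 2β alcohol. Protodesilylation before ring closure is the second risk. The fallback sets C2 after the ring is closed, not during it. Starting from 12, the cyclisation is run for conversion only and the 2β-hydroxy epimer of 13 F1 is taken on. A Mitsunobu inversion with 4-nitrobenzoic acid, PPh3 and diisopropyl azodicarboxylate gives the 2α-(4-nitrobenzoate) of 13 F2. Methanolysis with K2CO3 in methanol returns to the route at 13.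

**Step 4.** The palladium-catalysed silylation may stall at transmetalation with the unactivated disilane, or the hot reaction may attack the enone. The fallback gives up silicon as the nucleophile carrier. Starting from chloride 8, reduction with i-Bu2AlH gives the chloro diol F3 and Swern oxidation gives the chloro keto aldehyde F4. Treatment with CrCl2 in THF forms an allylchromium species that adds to the aldehyde only (Nozaki–Hiyama-type allylation) and closes ring A. The route is rejoined at 13, and the step 7 fallback is available if C2 comes out wrong.

**Step 11.** Deprotonation may not be selective, so that the enone is deprotonated at C6 and methylated at C8, or the enolate may be methylated on oxygen. The fallback avoids strong base. Starting from 16, condensation with N-butyl-2-methylpropan-1-amine gives the hindered enamine F5. C-methylation with iodomethane 2 in acetonitrile and buffered aqueous hydrolysis return to the route at 18. The face of attack is governed by the same axial C10 methyl.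

**Step 14.** The peracid may attack the enol ether carbon C8 in place of the remote C6, or facial selectivity may be incomplete. The fallback fixes the regiochemistry by topology. Starting from 20, singlet oxygen (O2, light, tetraphenylporphyrin, CH2Cl2, −78 °C) should add across C6 and C9 of the ring B diene from the open α face. This gives the 6α,9α-endoperoxide F6. Reduction of the peroxy ketal with PPh3 in wet THF collapses it to the γ-hydroxy enone and returns to the route at 21.

**Step 16.** The hydride reagent may cleave the acetate, or 1,2-reduction may compete. The fallback separates reduction and triflation and uses no nucleophilic hydride. Starting from 23, conjugate reduction with catalytic [(Ph3P)CuH]6 and a hydrosiloxane gives, after work-up, the saturated 6α-acetoxy-9-ketone F7 as a mixture of C8 epimers. Treatment with Tf2O and 2,6-di-tert-butyl-4-methylpyridine in CH2Cl2 gives the more substituted enol triflate and returns to the route at 25.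

## Further compounds

F1 | step 7 | 2β-hydroxy epimer of 13 | C1C=C(C)C(=O)[C@@]2(C)C[C@H](O)CC(=C)[C@H]12
F2 | step 7 | 2α-(4-nitrobenzoyloxy) ester of 13 | C1C=C(C)C(=O)[C@@]2(C)C[C@@H](OC(=O)c3ccc(cc3)[N+](=O)[O-])CC(=C)[C@H]12
F3 | step 4 | (5R,6S)-5-(3-chloroprop-1-en-2-yl)-6-(2-hydroxyethyl)-2,6-dimethylcyclohex-2-en-1-ol (C1 epimers) | C1C=C(C)C(O)[C@@](C)(CCO)[C@@H]1C(=C)CCl
F4 | step 4 | 2-[(1S,6R)-6-(3-chloroprop-1-en-2-yl)-1,3-dimethyl-2-oxocyclohex-3-en-1-yl]acetaldehyde | C1C=C(C)C(=O)[C@@](C)(CC=O)[C@@H]1C(=C)CCl
F5 | step 11 | N-butyl-N-(2-methylpropyl) enamine of aldehyde 16 | C1C=C(C)C(=O)[C@@]2(C)C[C@@H](O[Si](C)(C)C(C)(C)C)CC(=CN(CCCC)CC(C)C)[C@H]12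
F6 | step 14 | 6α,9α-epidioxy-2α,9β,19-tris(tert-butyldimethylsilyloxy)-4α,8,10β-trimethyl-5αH-octal-7-ene | CC(C)(C)[Si](C)(C)O[C@@]12OO[C@@H](C=C1C)[C@@H]3[C@]2(C)C[C@@H](O[Si](C)(C)C(C)(C)C)C[C@]3(C)CO[Si](C)(C)C(C)(C)C
F7 | step 16 | 6α-acetoxy-2α,19-bis(tert-butyldimethylsilyloxy)-4α,8,10β-trimethyl-5αH-decalin-9-one (C8 epimers) | CC(=O)O[C@H]1CC(C)C(=O)[C@@]2(C)C[C@@H](O[Si](C)(C)C(C)(C)C)C[C@](C)(CO[Si](C)(C)C(C)(C)C)[C@H]12
A1 | alternative 1 | ethyl (6E,8S,10E)-8-acetoxy-13-(tert-butyldiphenylsilyloxy)-2,6,10-trimethyl-3-oxotrideca-6,10-dienoate | CCOC(=O)C(C)C(=O)CC/C(C)=C/[C@@H](OC(C)=O)C/C(C)=C/CCO[Si](c1ccccc1)(c1ccccc1)C(C)(C)C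
A2 | alternative 1 | ethyl 6α-acetoxy-12-(tert-butyldiphenylsilyloxy)-3-oxo-13,14,15,16-tetranorlabd-8(17)-en-19-oate | CC(=O)O[C@H]1CC(=C)[C@H](CCO[Si](c2ccccc2)(c2ccccc2)C(C)(C)C)[C@@]2(C)CCC(=O)[C@](C)(C(=O)OCC)[C@H]12
A3 | alternative 2 | methyl (E)-2-[2-acetyl-5-(tert-butyldimethylsilyloxy)-3-(tert-butyldimethylsilyloxymethyl)-1,3-dimethylcyclohexyl]-3-(trifluoromethylsulfonyloxy)but-2-enoate, ring centres as in the target | CC(=O)[C@@H]1[C@@](C)(/C(C(=O)OC)=C(/C)OS(=O)(=O)C(F)(F)F)C[C@@H](O[Si](C)(C)C(C)(C)C)C[C@]1(C)CO[Si](C)(C)C(C)(C)C
A4 | alternative 2 | methyl 2α,19-bis(tert-butyldimethylsilyloxy)-6-oxo-12,13,14,15,16-pentanorlabd-8-en-11-oate | COC(=O)C1=C(C)CC(=O)[C@@H]2[C@]1(C)C[C@@H](O[Si](C)(C)C(C)(C)C)C[C@]2(C)CO[Si](C)(C)C(C)(C)C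
A5 | alternative 3 | 2,6-dimethyl-1,4-benzoquinone | CC1=CC(=O)C=C(C)C1=O
A6 | alternative 3 | methyl (2E)-4-(tert-butyldimethylsilyloxy)penta-2,4-dienoate | COC(=O)/C=C/C(=C)O[Si](C)(C)C(C)(C)C
A7 | alternative 3 | cis-fused adduct, methyl 2-(tert-butyldimethylsilyloxy)-8,10β-dimethyl-6,9-dioxo-5βH-octala-2,7-diene-4α-carboxylate | COC(=O)[C@@H]1C=C(O[Si](C)(C)C(C)(C)C)C[C@]2(C)C(=O)C(C)=CC(=O)[C@H]12
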